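**Remarks on the chemistry (assumptions)**
- Atom numbers used throughout: ring A = C1(H)=C2(OMe)–C3(=O)–C4(H)=C5(OMe), spiro atom C6, ring B = C7 (aryl), C8 (methyl), C9 (aryl), C10 (methyl), C11 (ethyl). "Aryl" means 2,4,5-trimethoxyphenyl. The same locants are used in the spiro[5.5]undecane names.
- Consistency check: 12 + 11 = 14 atom for atom (C18H20O6 + C17H24O3 = C35H44O9), and the descriptors of C6, C7, C8 and C11 in 14 map onto 15 without change in space, so no structure needed correcting. One point of logic is tightened: the first C–C bond of the key step must be irreversible if the acid is to control C7, so only the ring closure may equilibrate.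
- Which enantiomer of the chiral acid leads to the (7R) series cannot be predicted with confidence. TRIP, 3,3'-bis(2,4,6-triisopropylphenyl)-1,1'-binaphthyl-2,2'-diyl hydrogen phosphate, is used as whichever enantiomer the first runs call for.
- Compounds 1, 3, 6 and 7 and all reagents are taken to be catalogue chemicals.

## Structural features

Tatanan B is a spiro[5.5]undecane in which ring A, a cross-conjugated 2,5-dimethoxycyclohexa-2,5-dienone (C1–C5, carbonyl at C3), and ring B, a cyclohexane substituted at every carbon (C7–C11), share only the quaternary carbon C6. Ring B carries five contiguous CH stereocentres, C7 (aryl), C8 (methyl), C9 (aryl), C10 (methyl) and C11 (ethyl), and they enclose C6, which is itself a stereocentre because its two ring A neighbours differ (C1–H against C5–OMe). In the chair of ring B the C7 aryl, C8 methyl, C9 aryl and C11 ethyl are equatorial, the C10 methyl is axial and cis to both the C9 aryl and the C11 ethyl, and at C6 the methoxy-bearing C5 is equatorial while C1 is axial. Ring B has no heteroatom, so no stereocentre can be set or corrected through a functional group. The fragile parts are the dienone (rearrangement or loss of a C6 substituent under strong acid, easy reduction, nucleophilic attack) and the three very electron-rich arenes (oxidation, electrophilic attack). The real difficulty is the quaternary spiro stereocentre C6 wedged between the tertiary stereocentres C7 and C11, within a run of six adjacent stereocentres. Three features are exploited: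
- The C6–C7 bond links the para carbon of a latent phenol (oxygen at C3, activating methoxy at C5) to a doubly benzylic carbon, so it is the exocyclic bond of a para-quinone methide.
- The aryl group on C9 can carry a positive charge spread over C9–C11, so C8–C11 is a 2-aryl-1,3-diene.
- The hydrogens on C9 and C10 are cis, so an alkene left at C9–C10 is matched to a syn hydrogenation.

## Logic of the disconnections

15 ⇒ 14. The C9–H and C10–H bonds are cut, which puts a double bond between C9 and C10. These hydrogens are cis in 15, the pattern of a syn addition, and an alkene at this place is what an allyl-cation ring closure leaves behind. Two of the six stereocentres disappear. The forward step must add hydrogen to a tetrasubstituted styrene from the face opposite the C11 ethyl group and must spare the two double bonds of ring A.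

14 ⇒ 5 + 11 (through 12 and 13). The ring bonds C7–C8 and C6–C11 are cut. C7 is doubly benzylic and para to the ring A oxygen, so it is the electrophilic end of 12; C6 is the nucleophilic para carbon of the phenol that 12 becomes after the first bond; C8–C11 carries the aryl group that makes 13 viable. The spirobicycle, ring B and four stereocentres (C6, C7, C8, C11) fall to two achiral pieces of similar size. The forward step demands attack of the diene through C8 and not C11, control of C7 by a chiral acid, closure through C6 and not through an aromatic CH, and the all-equatorial relative configuration. Three design points are added to the bare disconnection: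
- 5 keeps its phenol free, because it anchors the acid and supplies the proton lost on dearomatisation.
- 11 is used in excess as one geometric isomer with (E) C10–C11, because this geometry decides C11.
- The water set free is trapped.

5 ⇒ 2 + 3 (through 4). The aryl–C7 bond on the ring A side is cut to an aryl anion and an aldehyde. The stereocentre of 5 need not be controlled because it is erased in 12. The demand is metalation of a bromophenol; using the phenoxide itself as the protecting group saves two steps.

2 ⇒ 1. The C–Br bond is cut. The demand is bromination para to the hydroxyl of 1.

11 ⇒ 10. The C8=C9 double bond is cut to a C9 ketone and a two-carbon ylide. This leads back to an enone in which the (E) C10–C11 bond is already present. The demand is olefination of a hindered aryl ketone and separation of the isomers of the new double bond.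

10 ⇒ 9. Only the oxidation level at C9 changes. The demand is an oxidant that tolerates an acid-sensitive, electron-rich allylic benzylic alcohol.

9 ⇒ 6 + 7 (through 8). The aryl–C9 bond is cut to an aryl anion and an enal. 7 brings C9, C10, C11, the C10 methyl, the ethyl group and the (E) geometry in one catalogue compound. The demand is 1,2-addition to the enal.

## Other disconnections considered

Alternative 1: The cut is the single bond C6–C11.
- Forward step: the open-chain phenol A1 (methyl (2E)-7-(4-hydroxy-2,5-dimethoxyphenyl)-4,6-dimethyl-5,7-bis(2,4,5-trimethoxyphenyl)hept-2-en-1-yl carbonate, C7–C10 already configured) would be ionised by [Ir(cod)Cl]2, a chiral phosphoramidite and Cs2CO3. The para carbon of the phenolate would attack the substituted end of the iridium allyl complex to give the 11-vinyl spirodienone A2. Hydrogenation of the vinyl group (RhCl(PPh3)3, H2) would finish 15.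
- In its favour: intramolecular iridium-catalysed allylic dearomatisation of para-substituted phenols is an established reaction class, whereas the chosen key step is not; on precedent this alternative is the better one. The medium is basic, so no cation is formed and neither indane formation nor acid damage to the dienone is an issue. The last reduction concerns a monosubstituted alkene and not a tetrasubstituted styrene. On these points too it is the better plan. C11 would be under catalyst control. C6 (which edge of ring A faces C7) rests on the substrate in both plans, so they are equal there.
- Against it: the step makes one bond and two stereocentres, so A1 must already hold the four contiguous stereocentres C7–C10 on a flexible chain, two of them diarylmethine centres with no neighbouring group to steer them. The difficulty is moved, not removed. The closure makes a six-membered ring through a fully substituted tether and uses a nucleophilic carbon flanked by the C5 methoxy group, which is the slow case of this reaction.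
- Step economy: a linear sequence well above ten steps to A1 is to be expected, against five linear steps in the chosen plan.

Alternative 2: The cuts are C6–C7 and C10–C11, a Diels–Alder retron in which ring A supplies the dienophile.
- Forward step: the quinone methide A3 (2,5-dimethoxy-4-propylidenecyclohexa-2,5-dien-1-one), made in the flask with Ag2O and bound to Sc(OTf)3 and a chiral pybox ligand, would react through C6 and C11 with the termini C7 and C10 of the silyloxydiene A4. The product would be the spirodienone A5 with a silyl enol ether at C8–C9.
- In its favour: like the chosen plan it is convergent and forms two bonds, ring B and four stereocentres (C6, C7, C10, C11) at once, so the two are equal here. The polarity is matched, the nucleophilic C10 meeting the electrophilic C11. A concerted path would carry the diene geometry into the C7/C10 relationship and has no indane side path, which is better than the chosen plan.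
- Against it: a quinone methide with hydrogens next to the methide carbon, as in A3, readily loses its reactivity by a hydrogen shift to the aromatic styrene form and by oligomerisation. Its trisubstituted exocyclic double bond would have to combine with a 1,2,3,4-tetrasubstituted diene and create the quaternary C6 next to the aryl-bearing C7. A single carbonyl oxygen offers the scandium complex only one-point binding, a weak basis for face selection.
- The main drawback comes after the step. C9 carries oxygen and not the aryl group, so the aryl must be introduced next to the ring A dienone. The hydrogens at C8 and C9 are trans in 15, which syn hydrogenation of a C8–C9 alkene cannot deliver. The chosen plan has the C9 aryl from the start and leaves the C9–C10 alkene, whose hydrogens are cis in 15.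
- Step economy: similar up to the key step, three to five steps more after it.

Alternative 3: The cuts are C8–C9 and C9–C10, so C9 with its aryl group is taken out of ring B, leaving the spiro[4.5] ketone A6.
- Forward step: Sc(OTf)3 would activate the C10 carbonyl of A6, the carbon of (2,4,5-trimethoxyphenyl)diazomethane A7 would add to it, and migration of C8 with loss of N2 would give the ring-expanded ketone A8 with the aryl at C9.
- In its favour: Lewis-acid-catalysed homologation of cyclic ketones with aryldiazomethanes is known chemistry, so it is better than the chosen plan on precedent. C9 in A8 is next to a ketone, so the equatorial aryl of 15 could be reached by equilibration and not by the facial selectivity of a hydrogenation, which is also better.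
- Against it: both carbons next to the C10 carbonyl (C8 and C11) are secondary and similarly substituted, so insertion on the wrong side is likely. The diazo compound can add as a 1,3-dipole to the electron-poor double bonds of ring A, and the Lewis acid can start a dienone–phenol rearrangement. A8 still lacks the C10 methyl: the hindered C10 ketone would have to be methylenated in the presence of the ring A carbonyl and reduced to the axial methyl, so a face-selective reduction is needed here as well (equal). Above all, A6 already contains the spiro centre C6 between the stereocentres C7 and C11, so the central problem is unsolved and A6 needs a route of its own.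
- Step economy: clearly longer than the chosen plan.

Key step: step 6

## Steps

Step 1
Reactants: 1 2,5-dimethoxyphenol
Product: 2 4-bromo-2,5-dimethoxyphenol
Conditions: NBS (1.0 equiv), MeCN, −20 °C to 0 °C
Reagents that add atoms: N-bromosuccinimide, O=C1CCC(=O)N1Br
Why: Electrophilic aromatic bromination; C4 is para to the hydroxyl, ortho to the C5 methoxy group and less crowded than C6 (between OH and OMe), so one equivalent of NBS at low temperature should give the 4-bromide. No stereocentre is formed.

Step 2
Reactants: 2 4-bromo-2,5-dimethoxyphenol; 3 2,4,5-trimethoxybenzaldehyde
Product: 5 racemic (4-hydroxy-2,5-dimethoxyphenyl)(2,4,5-trimethoxyphenyl)methanol, via dilithio phenoxide 4 (not isolated)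
Conditions: n-BuLi (1.0 equiv), THF, −78 °C; t-BuLi (2.0 equiv), −78 °C; then 3, −78 °C to 0 °C; aq. NH4Cl
Reagents that add atoms: none
Why: The first base turns the phenol into its lithium salt, which serves as the protecting group; bromine–lithium exchange on lithium bromophenoxides with t-BuLi is established and is helped here by the methoxy group next to the bromine. 1,2-Addition of 4 to the aldehyde gives the doubly benzylic carbinol, whose stereocentre is of no consequence because it is erased in step 6.

Step 3
Reactants: 6 1-bromo-2,4,5-trimethoxybenzene; 7 (E)-2-methylpent-2-enal
Product: 9 racemic (E)-2-methyl-1-(2,4,5-trimethoxyphenyl)pent-2-en-1-ol, via aryllithium 8 (not isolated)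
Conditions: n-BuLi, THF, −78 °C; then 7, −78 °C to 0 °C; aq. NH4Cl
Reagents that add atoms: none
Why: Bromine–lithium exchange followed by 1,2-addition of the hard aryllithium to the enal carbonyl; the (E) double bond of 7 is untouched and the racemic carbinol centre is removed in step 4.

Step 4
Reactants: 9 racemic (E)-2-methyl-1-(2,4,5-trimethoxyphenyl)pent-2-en-1-ol
Product: 10 (E)-2-methyl-1-(2,4,5-trimethoxyphenyl)pent-2-en-1-one
Conditions: MnO2 (10 equiv), CH2Cl2, rt
Reagents that add atoms: none
Why: MnO2 oxidises allylic and benzylic alcohols selectively under neutral conditions, which avoids acid-promoted ionisation of this very electron-rich carbinol and keeps the (E) alkene.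

Step 5
Reactants: 10 (E)-2-methyl-1-(2,4,5-trimethoxyphenyl)pent-2-en-1-one
Product: 11 (2Z,4E)-4-methyl-3-(2,4,5-trimethoxyphenyl)hepta-2,4-diene
Conditions: EtPPh3Br, KOtBu, THF, 0 °C; then 10, 0 °C to 60 °C; chromatography on AgNO3-impregnated silica
Reagents that add atoms: ethyltriphenylphosphonium bromide, CC[P+](c1ccccc1)(c1ccccc1)c1ccccc1.[Br-]
Why: Wittig olefination with the non-stabilised ethylidene ylide; 10 has no α-hydrogen and a substituted β-carbon, so carbonyl addition should prevail. The new C8–C9 bond is expected as a mixture from which the (2Z) isomer (methyl cis to the aryl group, which is twisted out of the diene plane in any case) is separated; the (4E) geometry comes unchanged from 7.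

Step 6
Reactants: 5 racemic (4-hydroxy-2,5-dimethoxyphenyl)(2,4,5-trimethoxyphenyl)methanol; 11 (2Z,4E)-4-methyl-3-(2,4,5-trimethoxyphenyl)hepta-2,4-diene
Product: 14 (6S,7R,8S,11R)-9,10-didehydrotatanan B, via quinone methide 12 (not isolated), via allyl cation 13 (not isolated)
Conditions: TRIP (10 mol%, enantiomer chosen for 7R in 14), 5 Å MS, CH2Cl2, −40 °C to −10 °C; 11 (1.5 equiv), 5 added slowly
Reagents that add atoms: none
Why: Proposed new method: the acid ionises 5 to the hydrogen-bonded quinone methide 12 (water goes to the sieves), the diene attacks the doubly benzylic C7 through C8, the only terminus whose attack places the charge on C9 where the trimethoxyphenyl group and the C10–C11 double bond share it (cation 13), and the phenol para carbon C6 then bonds to C11 with loss of the phenol proton to the phosphate; the closest known reaction types are chiral Brønsted-acid-catalysed 1,6-additions and formal annulations of para-quinone methides formed in situ and the dearomatising para-alkylation of phenols. Ring B, the only ring formed, closes in the 6-endo-trig mode on the allyl cation (C9=C10 stays inside the ring) and in the spiro (ipso) mode on the phenol. C7 is set in the first bond by the chiral phosphate, which is anchored to the phenolic OH of the ion pair and blocks one face of C7; this bond has to be irreversible at the low temperature used. C8 is set in the same open transition state, the C8 methyl turning away from the C7 aryl (trans on the later ring). C11 is set in the closure by the (E) geometry of C10–C11 inherited from 11 and a chair-like transition state with the C7 aryl and C8 methyl equatorial, which leaves the ethyl pseudo-equatorial and cis to the C7 aryl. C6 is set by the preference of the small C1–H edge of ring A for the axial site, so that the C5 methoxy edge is equatorial and turned away from the C7 aryl; the closure is reversible under the acid, which lets errors at C6 and C11 drain to this all-equatorial isomer. The step needs C8 over C11 regioselectivity in the first bond (secured by the C9 aryl) and six-ring ipso closure over indane formation (secured because C6 is activated by both the para OH and the ortho C5 methoxy group and attacks a secondary carbon, whereas the C7 aryl offers an ortho carbon activated by one methoxy group and would have to build a quaternary C9).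

Step 7
Reactants: 14 (6S,7R,8S,11R)-9,10-didehydrotatanan B
Product: 15 tatanan B
Conditions: H2 (20 bar), [Ir(cod)(PCy3)(py)]PF6 (10 mol%), CH2Cl2, rt
Reagents that add atoms: none
Why: Homogeneous hydrogenation with the cationic iridium complex, one of the few catalysts that reduce tetrasubstituted alkenes; syn addition gives the cis C9–H/C10–H pair of the target. In the half-chair of 14 with the C7 aryl, C8 methyl and C11 ethyl pseudo-equatorial, the axial C1–H edge of ring A covers the lower face, so both hydrogens should enter from the face opposite the C11 ethyl and give (9S,10S) with the C9 aryl equatorial and the C10 methyl axial. The ring A double bonds are conjugated to the carbonyl (one is a vinylogous ester) and are expected to react more slowly.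

## Compound list

1 | 2,5-dimethoxyphenol | COc1ccc(OC)c(O)c1 | starting material
2 | 4-bromo-2,5-dimethoxyphenol | COc1cc(Br)c(OC)cc1O | intermediate
3 | 2,4,5-trimethoxybenzaldehyde | COc1cc(OC)c(C=O)cc1OC | starting material
4 | lithium 4-lithio-2,5-dimethoxyphenolate (dilithio phenoxide) | [Li]c1cc(OC)c(O[Li])cc1OC | intermediate (not isolated)
5 | racemic (4-hydroxy-2,5-dimethoxyphenyl)(2,4,5-trimethoxyphenyl)methanol | COc1cc(OC)c(C(O)c2cc(OC)c(O)cc2OC)cc1OC | intermediate
6 | 1-bromo-2,4,5-trimethoxybenzene | COc1cc(OC)c(Br)cc1OC | starting material
7 | (E)-2-methylpent-2-enal | CC/C=C(C)/C=O | starting material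
8 | (2,4,5-trimethoxyphenyl)lithium | [Li]c1cc(OC)c(OC)cc1OC | intermediate (not isolated)
9 | racemic (E)-2-methyl-1-(2,4,5-trimethoxyphenyl)pent-2-en-1-ol | CC/C=C(C)/C(O)c1cc(OC)c(OC)cc1OC | intermediate
10 | (E)-2-methyl-1-(2,4,5-trimethoxyphenyl)pent-2-en-1-one | CC/C=C(C)/C(=O)c1cc(OC)c(OC)cc1OC | intermediate
11 | (2Z,4E)-4-methyl-3-(2,4,5-trimethoxyphenyl)hepta-2,4-diene | C/C=C(c1cc(OC)c(OC)cc1OC)/C(C)=C/CC | intermediate
12 | 2,5-dimethoxy-4-[(2,4,5-trimethoxyphenyl)methylidene]cyclohexa-2,5-dien-1-one (aryl on the side of C1–H) | O=C1C=C(OC)/C(=C/c2cc(OC)c(OC)cc2OC)C=C1OC | intermediate (not isolated)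
13 | (1S,2S)-1-(4-hydroxy-2,5-dimethoxyphenyl)-2,4-dimethyl-1,3-bis(2,4,5-trimethoxyphenyl)hept-3-en-5-ylium, one resonance form of the C9–C11 allyl cation, as its chiral phosphate ion pair (C7 and C8 arranged in space as in 14; the descriptors differ because the priorities change) | CC[CH+]C(C)=C(c1cc(OC)c(OC)cc1OC)[C@@H](C)[C@H](c1cc(OC)c(OC)cc1OC)c1cc(OC)c(O)cc1OC | intermediate (not isolated)
14 | (6S,7R,8S,11R)-11-ethyl-2,5-dimethoxy-8,10-dimethyl-7,9-bis(2,4,5-trimethoxyphenyl)spiro[5.5]undeca-1,4,9-trien-3-one (9,10-didehydrotatanan B) | CC[C@@H]1C(C)=C(c2cc(OC)c(OC)cc2OC)[C@@H](C)[C@H](c2cc(OC)c(OC)cc2OC)[C@]12C=C(OC)C(=O)C=C2OC | intermediate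
15 | tatanan B, (6S,7R,8R,9S,10S,11R)-11-ethyl-2,5-dimethoxy-8,10-dimethyl-7,9-bis(2,4,5-trimethoxyphenyl)spiro[5.5]undeca-1,4-dien-3-one | CC[C@@H]1[C@H](C)[C@H](c2cc(OC)c(OC)cc2OC)[C@@H](C)[C@H](c2cc(OC)c(OC)cc2OC)[C@]12C=C(OC)C(=O)C=C2OC | target

## Step count and least certain steps

Total: 7 steps. Longest linear sequence: 5 steps (6 → 9 → 10 → 11 → 14 → 15; steps 3, 4, 5, 6, 7).

**Step 6 (key step, the only step beyond known chemistry).**
- Most likely failure: closure of cation 13 through an aromatic CH ortho to C7 (five-membered ring) in place of closure through C6, because the ipso carbon is crowded by the C5 methoxy group and the cation is long-lived.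
- Further risks: weak face discrimination at C7, since the phosphate is held at the remote phenolic OH; the wrong C7/C8 relationship from the open transition state; acid-induced self-addition of the diene or of 5; slow reaction because the quinone methide is strongly stabilised. A stronger or more confined chiral acid would be the first change of conditions.
- Fallback (known reaction types only; sets out from 5, returns at 13 and so at 14): the two bonds are made in separate operations.
  - Commercial 1-(2,4,5-trimethoxyphenyl)propan-1-one is converted (LiN(SiMe3)2, Me3SiCl) into (Z)-trimethyl{[1-(2,4,5-trimethoxyphenyl)prop-1-en-1-yl]oxy}silane F1.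
  - F1 is added to 12, generated from 5 with the chiral phosphoric acid (of the hand appropriate for F2) and sieves. Acid-catalysed 1,6-addition of enol silanes to para-quinone methides is a documented reaction type. The product is the ketone (2S,3S)-3-(4-hydroxy-2,5-dimethoxyphenyl)-2-methyl-1,3-bis(2,4,5-trimethoxyphenyl)propan-1-one F2, with C7 and C8 in place and open to purification by crystallisation.
  - Pent-2-yne is hydrozirconated with Cp2Zr(H)Cl and brominated with NBS to (E)-2-bromopent-2-ene F3. t-BuLi and CeCl3 turn F3 into the alkenylcerium dichloride, which is added in excess to the ketone of F2 (the phenol consumes one equivalent). This gives the tertiary allylic alcohol (1S,2S,4E)-1-(4-hydroxy-2,5-dimethoxyphenyl)-2,4-dimethyl-1,3-bis(2,4,5-trimethoxyphenyl)hept-4-en-3-ol F4 as a mixture at C9.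
  - A mild acid (diphenyl phosphate, CH2Cl2, −20 °C) ionises F4 to 13, which closes to 14 by intramolecular dearomatising para-alkylation of the phenol.

**Step 7.**
- Most likely failure: low conversion, because the alkene is tetrasubstituted and flanked by two stereocentres and an ortho-substituted aryl group.
- Further risks: competing saturation of the C1=C2 bond of ring A; loss of facial selectivity if 14 populates another half-chair.
- Fallback (from 14 directly to 15): hydrogen-atom-transfer hydrogenation with Mn(dpm)3, PhSiH3 and t-BuOOH in i-PrOH. A manganese hydride gives a hydrogen atom to C10 from the open face, and the tertiary benzylic C9 radical then takes its hydrogen axially so that the aryl ends equatorial. The mechanism is radical and stepwise and needs no coordination of the alkene to a metal, so crowding matters less. It makes no new compound (F0).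

**Step 5.**
- Most likely failure: deprotonation of 10 at the γ-position by the basic ylide instead of addition to the hindered carbonyl, and lack of control over the geometry of the new double bond.
- Fallback (from 10, returns at 11): addition–elimination in place of olefination. EtMgBr with CeCl3 adds 1,2 to give racemic (E)-4-methyl-3-(2,4,5-trimethoxyphenyl)hept-4-en-3-ol F5. Dehydration with methyl N-(triethylammoniosulfonyl)carbamate (inner salt) in benzene at 50 °C proceeds by syn elimination; the only β-hydrogens are on the ethyl CH2, so the double bond can form only at C8–C9.

**Step 2.**
- Most likely failure: incomplete bromine–lithium exchange and aggregation of the electron-rich dianion, leading to protonation in place of addition.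
- Fallback (from 2, returns at 5): protecting-group detour. TBSCl and imidazole in DMF give tert-butyl(4-bromo-2,5-dimethoxyphenoxy)dimethylsilane F6. Exchange with n-BuLi at −78 °C and addition to 3 give [4-(tert-butyldimethylsilyloxy)-2,5-dimethoxyphenyl](2,4,5-trimethoxyphenyl)methanol F7. TBAF buffered with AcOH in THF at 0 °C frees the phenol.

## Further compounds

F1 | step 6 | (Z)-trimethyl{[1-(2,4,5-trimethoxyphenyl)prop-1-en-1-yl]oxy}silane | C/C=C(\O[Si](C)(C)C)c1cc(OC)c(OC)cc1OC
F2 | step 6 | (2S,3S)-3-(4-hydroxy-2,5-dimethoxyphenyl)-2-methyl-1,3-bis(2,4,5-trimethoxyphenyl)propan-1-one | O=C(c1cc(OC)c(OC)cc1OC)[C@@H](C)[C@H](c1cc(OC)c(OC)cc1OC)c1cc(OC)c(O)cc1OC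
F3 | step 6 | (E)-2-bromopent-2-ene | CC/C=C(C)/Br
F4 | step 6 | (1S,2S,4E)-1-(4-hydroxy-2,5-dimethoxyphenyl)-2,4-dimethyl-1,3-bis(2,4,5-trimethoxyphenyl)hept-4-en-3-ol (mixture at C3) | CC/C=C(C)/C(O)(c1cc(OC)c(OC)cc1OC)[C@@H](C)[C@H](c1cc(OC)c(OC)cc1OC)c1cc(OC)c(O)cc1OC
F0 | step 7 | none | none
F5 | step 5 | racemic (E)-4-methyl-3-(2,4,5-trimethoxyphenyl)hept-4-en-3-ol | CC/C=C(C)/C(O)(CC)c1cc(OC)c(OC)cc1OC
F6 | step 2 | tert-butyl(4-bromo-2,5-dimethoxyphenoxy)dimethylsilane | COc1cc(Br)c(OC)cc1O[Si](C)(C)C(C)(C)C
F7 | step 2 | racemic [4-(tert-butyldimethylsilyloxy)-2,5-dimethoxyphenyl](2,4,5-trimethoxyphenyl)methanol | COc1cc(OC)c(C(O)c2cc(OC)c(O[Si](C)(C)C(C)(C)C)cc2OC)cc1OC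
A1 | alternative 1 | methyl (2E)-7-(4-hydroxy-2,5-dimethoxyphenyl)-4,6-dimethyl-5,7-bis(2,4,5-trimethoxyphenyl)hept-2-en-1-yl carbonate, configured at C7–C10 as in tatanan B | COC(=O)OC/C=C/[C@H](C)[C@H](c1cc(OC)c(OC)cc1OC)[C@@H](C)[C@H](c1cc(OC)c(OC)cc1OC)c1cc(OC)c(O)cc1OC
A2 | alternative 1 | 11-vinyl analogue of tatanan B (11-ethenyl-2,5-dimethoxy-8,10-dimethyl-7,9-bis(2,4,5-trimethoxyphenyl)spiro[5.5]undeca-1,4-dien-3-one) | C=C[C@@H]1[C@H](C)[C@H](c2cc(OC)c(OC)cc2OC)[C@@H](C)[C@H](c2cc(OC)c(OC)cc2OC)[C@]12C=C(OC)C(=O)C=C2OC
A3 | alternative 2 | 2,5-dimethoxy-4-propylidenecyclohexa-2,5-dien-1-one (ethyl on the side of C1–H) | O=C1C=C(OC)/C(=C/CC)C=C1OC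
A4 | alternative 2 | tert-butyl{[(2Z,4E)-4-methyl-5-(2,4,5-trimethoxyphenyl)penta-2,4-dien-3-yl]oxy}dimethylsilane | C/C=C(O[Si](C)(C)C(C)(C)C)/C(C)=C/c1cc(OC)c(OC)cc1OC
A5 | alternative 2 | 9-(tert-butyldimethylsilyloxy)-11-ethyl-2,5-dimethoxy-8,10-dimethyl-7-(2,4,5-trimethoxyphenyl)spiro[5.5]undeca-1,4,8-trien-3-one, configured at C6, C7, C10, C11 as in tatanan B | CC[C@@H]1[C@H](C)C(O[Si](C)(C)C(C)(C)C)=C(C)[C@H](c2cc(OC)c(OC)cc2OC)[C@]12C=C(OC)C(=O)C=C2OC
A6 | alternative 3 | 1-ethyl-6,9-dimethoxy-3-methyl-4-(2,4,5-trimethoxyphenyl)spiro[4.5]deca-6,9-diene-2,8-dione, configured as the corresponding centres of tatanan B | CC[C@@H]1C(=O)[C@@H](C)[C@H](c2cc(OC)c(OC)cc2OC)[C@]12C=C(OC)C(=O)C=C2OC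
A7 | alternative 3 | (2,4,5-trimethoxyphenyl)diazomethane | [N-]=[N+]=Cc1cc(OC)c(OC)cc1OC
A8 | alternative 3 | 11-ethyl-2,5-dimethoxy-8-methyl-7,9-bis(2,4,5-trimethoxyphenyl)spiro[5.5]undeca-1,4-diene-3,10-dione, configured as the corresponding centres of tatanan B | CC[C@@H]1C(=O)[C@H](c2cc(OC)c(OC)cc2OC)[C@@H](C)[C@H](c2cc(OC)c(OC)cc2OC)[C@]12C=C(OC)C(=O)C=C2OC
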